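**Retrosynthetic overview**

1. Bisabolane numbering: ring A is C1H2–C2–C3(CH3)–C4(OH)–C5(OAng)–C6, and C6 carries C7(=C14H2)–C8H(OAng)–C9H2–C10–C11(CH3)2. The route rests on the C2=C3(CH3)–C4(OH) allylic alcohol of ring A before its epoxidation, the retron of an alkenyl-metal addition to a C4 aldehyde.
2. Last disconnections: C10–C11 oxirane (Shi epoxidation), C2–C3 oxirane (delivered from C4–OH), C4 carbinol (Luche reduction of the ring enone), C5 and C8 angelates.
3. Side chain: C7–C8 by Ni/Cr coupling of a C7 enol triflate with 4-methylpent-3-enal; C8 by Corey–Bakshi–Shibata reduction.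
4. Ring A: C3–C4 by intramolecular Nozaki–Hiyama–Kishi addition of a (Z)-alkenyl iodide to the C4 aldehyde; C5 and C6 by an Evans syn-aldol; the Z-iodide from but-2-yn-1-ol.
5. Ring order: carbocycle A (step 11), then the C2–C3 oxirane (step 25), then the C10–C11 oxirane (step 26).

Key step: step 11

Assumption: step 11 is not expected to control C4; compounds 20 to 34 are drawn as the 4,5-cis epimer, and the 4,5-trans epimer would follow the same steps to the common enone 35.

**Route**

Step 1
Reactants: 1 but-2-yn-1-ol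
Product: 3 (Z)-3-iodobut-2-en-1-ol, via cyclic alkenylaluminate 2 (not isolated)
Conditions: NaAlH2(OCH2CH2OCH3)2, THF, 0 °C to rt; then I2, THF, –78 to 0 °C
Reagents that add atoms: iodine, II; sodium bis(2-methoxyethoxy)aluminium dihydride, [Na+].COCCO[AlH2-]OCCOC (aluminium, sodium and alkoxy groups in 2 only)
Why: Hydroxyl-directed trans-hydroalumination of a propargylic alcohol puts hydride on C2 and aluminium on C3 within the five-membered alkoxyaluminate 2, and iodinolysis with retention leaves iodine cis to CH2OH, which is the Z-iodoalkene.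

Step 2
Reactants: 3 (Z)-3-iodobut-2-en-1-ol
Product: 4 (Z)-1-bromo-3-iodobut-2-ene
Conditions: CBr4, PPh3, CH2Cl2, 0 °C
Reagents that add atoms: carbon tetrabromide, BrC(Br)(Br)Br
Why: Appel reaction, in which bromide displaces the alkoxyphosphonium of the primary allylic alcohol without touching the alkenyl iodide or its geometry.

Step 3
Reactants: 4 (Z)-1-bromo-3-iodobut-2-ene; 5 tert-butyl acetate
Product: 7 tert-butyl (Z)-5-iodohex-4-enoate, via lithium enolate 6 (not isolated)
Conditions: LiN(iPr)2, THF, –78 °C; then 4, –78 to 0 °C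
Reagents that add atoms: lithium diisopropylamide, [Li+].CC(C)[N-]C(C)C (lithium in 6 only)
Why: Ester enolate alkylation, in which the lithium enolate of tert-butyl acetate displaces the primary allylic bromide by SN2 and the hindered ester suppresses self-condensation.

Step 4
Reactants: 7 tert-butyl (Z)-5-iodohex-4-enoate
Product: 8 (Z)-5-iodohex-4-enoic acid
Conditions: CF3CO2H, CH2Cl2, 0 °C to rt
Reagents that add atoms: none
Why: Acidolysis of the tert-butyl ester through the tert-butyl cation (lost as 2-methylpropene) frees the acid, and the alkenyl iodide is inert to trifluoroacetic acid.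

Step 5
Reactants: 8 (Z)-5-iodohex-4-enoic acid; 9 (R)-4-benzyl-1,3-oxazolidin-2-one
Product: 11 (R)-4-benzyl-3-[(Z)-5-iodohex-4-enoyl]-1,3-oxazolidin-2-one, via mixed pivalic anhydride 10 (not isolated)
Conditions: t-BuCOCl, Et3N, THF, –20 °C; then 9, LiCl, –20 °C to rt
Reagents that add atoms: pivaloyl chloride, CC(C)(C)C(=O)Cl (pivaloyl group in 10 only)
Why: N-Acylation through a mixed pivalic anhydride, in which the oxazolidinone activated by LiCl attacks the unhindered carbonyl of 10, a standard way to load the auxiliary without a strong base.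

Step 6
Reactants: 11 (R)-4-benzyl-3-[(Z)-5-iodohex-4-enoyl]-1,3-oxazolidin-2-one; 12 (tert-butyldimethylsilyloxy)acetaldehyde
Product: 14 (R)-4-benzyl-3-[(2R,3R)-4-(tert-butyldimethylsilyloxy)-3-hydroxy-2-[(Z)-3-iodobut-2-enyl]butanoyl]-1,3-oxazolidin-2-one, via Z-boron enolate 13 (not isolated)
Conditions: Bu2BOTf, iPr2NEt, CH2Cl2, –78 to 0 °C; then 12, –78 to 0 °C; then H2O2, MeOH, pH 7 buffer (KH2PO4/Na2HPO4), 0 °C
Reagents that add atoms: dibutylboron triflate, CCCCB(CCCC)OS(=O)(=O)C(F)(F)F (dibutylboryl group in 13 only)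
Why: Evans syn-aldol reaction, in which the Z-boron enolate reacts through a closed chair transition state on the enolate face away from the benzyl group and so sets C6 and C5 together as 2R,3R (side chain and hydroxyl syn) with the R-auxiliary.

Step 7
Reactants: 14 aldol adduct
Product: 15 (2R,3R)-4-(tert-butyldimethylsilyloxy)-3-hydroxy-2-[(Z)-3-iodobut-2-enyl]-N-methoxy-N-methylbutanamide
Conditions: MeONHMe·HCl, AlMe3, CH2Cl2, –20 to 0 °C; aq. potassium sodium tartrate work-up
Reagents that add atoms: N,O-dimethylhydroxylamine hydrochloride, CNOC.Cl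
Why: Weinreb transamidation with the aluminium amide, in which the free C5 hydroxyl binds aluminium and directs attack to the exocyclic imide carbonyl, releasing the auxiliary without epimerising C6.

Step 8
Reactants: 15 β-hydroxy Weinreb amide
Product: 16 (2R,3R)-3,4-bis(tert-butyldimethylsilyloxy)-2-[(Z)-3-iodobut-2-enyl]-N-methoxy-N-methylbutanamide
Conditions: t-BuMe2SiOTf, 2,6-lutidine, CH2Cl2, –78 to 0 °C
Reagents that add atoms: tert-butyldimethylsilyl triflate, CC(C)(C)[Si](C)(C)OS(=O)(=O)C(F)(F)F
Why: Silylation of the secondary C5 hydroxyl with the silyl triflate and a hindered base is fast at low temperature and blocks retro-aldol cleavage and β-elimination in the later steps.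

Step 9
Reactants: 16 bis-silyl ether
Product: 17 (2R,3R)-3-(tert-butyldimethylsilyloxy)-4-hydroxy-2-[(Z)-3-iodobut-2-enyl]-N-methoxy-N-methylbutanamide
Conditions: HF·pyridine, pyridine, THF, 0 °C; crude product taken on at once
Reagents that add atoms: none
Why: Selective desilylation, in which buffered HF·pyridine cleaves the unhindered primary silyl ether far faster than the secondary one at C5, while the buffered medium and immediate use of 17 limit lactonisation of the γ-hydroxy amide.

Step 10
Reactants: 17 primary alcohol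
Product: 18 (2R,3R)-3-(tert-butyldimethylsilyloxy)-2-[(Z)-3-iodobut-2-enyl]-N-methoxy-N-methyl-4-oxobutanamide (the iodoalkenyl aldehyde)
Conditions: Dess–Martin periodinane, pyridine, CH2Cl2, 0 °C to rt
Reagents that add atoms: none
Why: Dess–Martin oxidation of the primary alcohol under pyridine buffering gives the α-silyloxy aldehyde without epimerising C5 and without over-oxidation.

Step 11
Reactants: 18 iodoalkenyl aldehyde
Product: 20 (1R,5S,6R)-6-(tert-butyldimethylsilyloxy)-5-hydroxy-N-methoxy-N,4-dimethylcyclohex-3-ene-1-carboxamide (ring A; C4–OH drawn cis to C5–OSi and C6–C7), via alkenylchromium dichloride 19 (not isolated)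
Conditions: CrCl2 (excess), NiCl2 (cat.), degassed DMF, rt, high dilution (slow addition of 18)
Reagents that add atoms: chromium dichloride, Cl[Cr]Cl (chromium in 19 only)
Why: Zerovalent nickel, formed from NiCl2 by CrCl2, inserts into the C3–I bond with retention, the alkenyl group passes to trivalent chromium to give 19, and 19 adds to the C4 aldehyde. The closest known reaction type is the intramolecular Nozaki–Hiyama–Kishi cyclisation of iodoalkenyl aldehydes to 2-methylcycloalk-2-enols. Ring A closes in the 6-exo-trig mode at the carbonyl carbon, and the Z geometry (C1 and the metal cis on C2=C3) allows only the six-membered ring with the alkene endocyclic. C4 is the only new stereocentre; addition anti to the C5–O bond and the preference of the chromium-bound oxygen for a pseudo-equatorial site both act on it, but its configuration is not relied on because C4 is oxidised in step 22 and reset in step 24. The step needs chemoselectivity for the aldehyde over the Weinreb amide, which the low basicity and carbonyl selectivity of alkenylchromium reagents secure, and ring closure over intermolecular addition, which high dilution secures. C5 and C6 enter with the cis relation from step 6 and are not touched.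

Step 12
Reactants: 20 cyclohexenol
Product: 21 (1R,5S,6R)-6-(tert-butyldimethylsilyloxy)-N-methoxy-N,4-dimethyl-5-(triethylsilyloxy)cyclohex-3-ene-1-carboxamide
Conditions: Et3SiOTf, 2,6-lutidine, CH2Cl2, –78 °C
Reagents that add atoms: triethylsilyl triflate, CC[Si](CC)(CC)OS(=O)(=O)C(F)(F)F
Why: Silylation with the silyl triflate caps the hindered allylic C4 hydroxyl so that the Grignard, amide-base and chromium steps see no free OH, and the triethylsilyl group is later removed together with the C5 silyl ether.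

Step 13
Reactants: 21 silylated Weinreb amide
Product: 22 1-[(1R,5S,6R)-6-(tert-butyldimethylsilyloxy)-4-methyl-5-(triethylsilyloxy)cyclohex-3-en-1-yl]ethan-1-one (C7 methyl ketone)
Conditions: MeMgBr, THF, 0 °C; aq. NH4Cl
Reagents that add atoms: methylmagnesium bromide, C[Mg]Br
Why: Weinreb ketone synthesis, in which the magnesium-chelated tetrahedral intermediate stops at single addition and collapses only on work-up, so that the methyl ketone forms without over-addition or C6 epimerisation.

Step 14
Reactants: 22 methyl ketone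
Product: 24 1-[(1R,5S,6R)-6-(tert-butyldimethylsilyloxy)-4-methyl-5-(triethylsilyloxy)cyclohex-3-en-1-yl]ethenyl trifluoromethanesulfonate, via potassium enolate 23 (not isolated)
Conditions: KN(SiMe3)2, THF, –78 °C; then PhNTf2, –78 to 0 °C
Reagents that add atoms: N-phenylbis(trifluoromethanesulfonimide), O=S(=O)(N(c1ccccc1)S(=O)(=O)C(F)(F)F)C(F)(F)F; potassium bis(trimethylsilyl)amide, [K+].C[Si](C)(C)[N-][Si](C)(C)C (potassium in 23 only)
Why: Kinetic enolisation and O-triflation, in which the bulky amide base removes a proton from the C14 methyl group and not from the hindered C6 methine at –78 °C, and PhNTf2 traps the terminal enolate as the 1,1-disubstituted enol triflate.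

Step 15
Reactants: 25 4-methylpent-3-en-1-ol
Product: 26 4-methylpent-3-enal
Conditions: Dess–Martin periodinane, pyridine, CH2Cl2, 0 °C; solution used directly
Reagents that add atoms: none
Why: Dess–Martin oxidation under pyridine buffering gives the β,γ-unsaturated aldehyde without acid- or base-induced migration of the double bond into conjugation.

Step 16
Reactants: 24 enol triflate; 26 4-methylpent-3-enal
Product: 28 (4S,5R,6S)-5-(tert-butyldimethylsilyloxy)-4-(triethylsilyloxy)bisabola-2,7(14),10-trien-8-ol (C8 epimers), via alkenylchromium dichloride 27 (not isolated)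
Conditions: CrCl2 (excess), NiCl2 (cat.), DMF, rt
Reagents that add atoms: chromium dichloride, Cl[Cr]Cl (chromium in 27 only)
Why: Intermolecular Nozaki–Hiyama–Kishi coupling, in which nickel activates the enol triflate and the alkenylchromium 27 adds only to the aldehyde and is too weakly basic to enolise it, forming C7–C8 with C8 left to be set in step 18.

Step 17
Reactants: 28 allylic alcohol (C8 epimers)
Product: 29 (4S,5R,6S)-5-(tert-butyldimethylsilyloxy)-4-(triethylsilyloxy)bisabola-2,7(14),10-trien-8-one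
Conditions: Dess–Martin periodinane, pyridine, CH2Cl2, 0 °C
Reagents that add atoms: none
Why: Dess–Martin oxidation of the secondary allylic alcohol converges both C8 epimers on the α-methylene ketone under buffered, non-isomerising conditions.

Step 18
Reactants: 29 α-methylene ketone
Product: 30 (4S,5R,6S,8S)-5-(tert-butyldimethylsilyloxy)-4-(triethylsilyloxy)bisabola-2,7(14),10-trien-8-ol
Conditions: (R)-1-methyl-3,3-diphenyltetrahydro-1H,3H-pyrrolo[1,2-c][1,3,2]oxazaborole ((R)-Me-CBS oxazaborolidine, cat.), catecholborane, toluene, –78 °C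
Reagents that add atoms: none
Why: Corey–Bakshi–Shibata reduction, in which the α-branched alkenyl group (C7) is the large and the C9 methylene the small substituent, so that the R-oxazaborolidine delivers hydride to the face that gives 8S, under reagent control and as 1,2-reduction only.

Step 19
Reactants: 31 angelic acid
Product: 32 angelic 2,4,6-trichlorobenzoic anhydride
Conditions: 2,4,6-Cl3C6H2COCl, Et3N, toluene, rt; Et3NHCl filtered off under argon, filtrate concentrated; crude 32 kept as a toluene solution at –20 °C, one batch sized for steps 20 and 23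
Reagents that add atoms: 2,4,6-trichlorobenzoyl chloride, O=C(Cl)c1c(Cl)cc(Cl)cc1Cl
Why: Yamaguchi-type mixed-anhydride formation, in which triethylammonium angelate attacks the aroyl chloride at room temperature and no nucleophilic acyl-transfer catalyst is present that could add to the angeloyl group and turn it into the E isomer.

Step 20
Reactants: 30 (8S)-alcohol; 32 angelic 2,4,6-trichlorobenzoic anhydride
Product: 33 (4S,5R,6S,8S)-5-(tert-butyldimethylsilyloxy)-4-(triethylsilyloxy)bisabola-2,7(14),10-trien-8-yl angelate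
Conditions: 32, 2,6-lutidine, toluene, 80 °C
Reagents that add atoms: none
Why: Mixed-anhydride esterification, in which the alcohol attacks the angeloyl carbonyl of 32 because the flanked aroyl carbonyl is shielded, while the hindered pyridine takes up the liberated acid so that the silyl ethers survive and the angelate keeps its Z geometry.

Step 21
Reactants: 33 bis-silyl angelate
Product: 34 (4S,5R,6S,8S)-4,5-dihydroxybisabola-2,7(14),10-trien-8-yl angelate
Conditions: HF·pyridine, pyridine, THF, 0 °C to rt
Reagents that add atoms: none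
Why: Fluoride-mediated desilylation removes both the triethylsilyl and the tert-butyldimethylsilyl ether under buffered, mildly acidic conditions that leave the allylic angelate and the alkenes untouched.

Step 22
Reactants: 34 diol
Product: 35 (5R,6S,8S)-5-hydroxy-4-oxobisabola-2,7(14),10-trien-8-yl angelate
Conditions: MnO2, CH2Cl2, rt
Reagents that add atoms: none
Why: Chemoselective allylic oxidation, in which MnO2 oxidises only the allylic C4 hydroxyl to the enone, so that C4 is differentiated from the saturated C5 hydroxyl and the C4 configuration left by step 11 is erased.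

Step 23
Reactants: 35 α-hydroxy enone; 32 angelic 2,4,6-trichlorobenzoic anhydride
Product: 36 (5R,6S,8S)-4-oxobisabola-2,7(14),10-triene-5,8-diyl diangelate
Conditions: 32 (second portion of the batch from step 19), 2,6-lutidine, toluene, 80 °C
Reagents that add atoms: none
Why: The same mixed-anhydride esterification acylates the C5 hydroxyl of the α-ketol, and the hindered, weakly basic pyridine keeps C5, now α to the ketone, from epimerising and the angelate from isomerising.

Step 24
Reactants: 36 bis-angelate enone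
Product: 37 (4S,5R,6S,8S)-4-hydroxybisabola-2,7(14),10-triene-5,8-diyl diangelate
Conditions: NaBH4, CeCl3·7H2O, MeOH, –78 °C
Reagents that add atoms: none
Why: Luche reduction, in which borohydride assisted by CeCl3 adds 1,2 to the enone by axial attack on the face opposite the pseudo-axial C5–O bond and the C6 side chain, so that the C4 hydroxyl ends cis to both, and the conjugated esters are not reduced.

Step 25
Reactants: 37 allylic alcohol
Product: 38 (2S,3R,4R,5R,6S,8S)-2,3-epoxy-4-hydroxybisabola-7(14),10-diene-5,8-diyl diangelate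
Conditions: VO(acac)2 (cat.), t-BuOOH, CH2Cl2, 0 °C to rt
Reagents that add atoms: tert-butyl hydroperoxide, CC(C)(C)OO
Why: Vanadium-catalysed hydroxyl-directed epoxidation, in which the C4 vanadate ester delivers the peroxide oxygen to the same face of C2=C3 and sets C2 and C3 cis to the C4 hydroxyl, while the undirected C7=C14, C10=C11 and angelate alkenes react much more slowly.

Step 26
Reactants: 38 epoxy alcohol
Product: 39 CNP0235377.1, (2S,3R,4R,5R,6S,8S,10R)-2,3:10,11-diepoxy-4-hydroxybisabol-7(14)-ene-5,8-diyl diangelate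
Conditions: 1,2:4,5-di-O-isopropylidene-β-D-erythro-2,3-hexodiulo-2,6-pyranose (D-fructose-derived Shi ketone), KHSO5 (as 2KHSO5·KHSO4·K2SO4), NaHCO3, MeCN/aq. Na2H2EDTA, 0 °C
Reagents that add atoms: potassium peroxymonosulfate, [K+].[O-]S(=O)(=O)OO
Why: Shi epoxidation, in which the dioxirane of the D-fructose-derived ketone attacks the electron-rich trisubstituted C10=C11 alkene through a spiro transition state in the facial sense known for trisubstituted alkenes and gives 10R, while the 1,1-disubstituted and conjugated alkenes are too electron-poor to compete and the near-neutral buffer limits acyl migration.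

**Compound list**

1 | but-2-yn-1-ol | CC#CCO | starting material
2 | sodium 2,2-bis(2-methoxyethoxy)-3-methyl-2,5-dihydro-1,2-oxaluminol-2-uide (cyclic alkenylaluminate) | CC1=CCO[Al-]1(OCCOC)OCCOC.[Na+] | intermediate
3 | (Z)-3-iodobut-2-en-1-ol | OC/C=C(/C)I | intermediate
4 | (Z)-1-bromo-3-iodobut-2-ene | BrC/C=C(/C)I | intermediate
5 | tert-butyl acetate | CC(=O)OC(C)(C)C | starting material
6 | lithium enolate of tert-butyl acetate | [Li]OC(=C)OC(C)(C)C | intermediate
7 | tert-butyl (Z)-5-iodohex-4-enoate | CC(C)(C)OC(=O)CC/C=C(/C)I | intermediate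
8 | (Z)-5-iodohex-4-enoic acid | OC(=O)CC/C=C(/C)I | intermediate
9 | (R)-4-benzyl-1,3-oxazolidin-2-one | O=C1N[C@H](Cc2ccccc2)CO1 | starting material
10 | (Z)-5-iodohex-4-enoic pivalic anhydride | CC(C)(C)C(=O)OC(=O)CC/C=C(/C)I | intermediate
11 | (R)-4-benzyl-3-[(Z)-5-iodohex-4-enoyl]-1,3-oxazolidin-2-one | O=C(CC/C=C(/C)I)N1C(=O)OC[C@H]1Cc1ccccc1 | intermediate
12 | (tert-butyldimethylsilyloxy)acetaldehyde | CC(C)(C)[Si](C)(C)OCC=O | starting material
13 | (Z)-dibutylboron enolate of 11 | CCCCB(CCCC)O/C(=C\C/C=C(/C)I)N1C(=O)OC[C@H]1Cc1ccccc1 | intermediate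
14 | (R)-4-benzyl-3-[(2R,3R)-4-(tert-butyldimethylsilyloxy)-3-hydroxy-2-[(Z)-3-iodobut-2-enyl]butanoyl]-1,3-oxazolidin-2-one | O=C([C@H](C/C=C(/C)I)[C@@H](O)CO[Si](C)(C)C(C)(C)C)N1C(=O)OC[C@H]1Cc1ccccc1 | intermediate
15 | (2R,3R)-4-(tert-butyldimethylsilyloxy)-3-hydroxy-2-[(Z)-3-iodobut-2-enyl]-N-methoxy-N-methylbutanamide | CON(C)C(=O)[C@H](C/C=C(/C)I)[C@@H](O)CO[Si](C)(C)C(C)(C)C | intermediate
16 | (2R,3R)-3,4-bis(tert-butyldimethylsilyloxy)-2-[(Z)-3-iodobut-2-enyl]-N-methoxy-N-methylbutanamide | CON(C)C(=O)[C@H](C/C=C(/C)I)[C@@H](O[Si](C)(C)C(C)(C)C)CO[Si](C)(C)C(C)(C)C | intermediate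
17 | (2R,3R)-3-(tert-butyldimethylsilyloxy)-4-hydroxy-2-[(Z)-3-iodobut-2-enyl]-N-methoxy-N-methylbutanamide | CON(C)C(=O)[C@H](C/C=C(/C)I)[C@@H](O[Si](C)(C)C(C)(C)C)CO | intermediate
18 | (2R,3R)-3-(tert-butyldimethylsilyloxy)-2-[(Z)-3-iodobut-2-enyl]-N-methoxy-N-methyl-4-oxobutanamide | CON(C)C(=O)[C@H](C/C=C(/C)I)[C@@H](O[Si](C)(C)C(C)(C)C)C=O | intermediate
19 | alkenylchromium dichloride derived from 18 | CON(C)C(=O)[C@H](C/C=C(/C)[Cr](Cl)Cl)[C@@H](O[Si](C)(C)C(C)(C)C)C=O | intermediate
20 | (1R,5S,6R)-6-(tert-butyldimethylsilyloxy)-5-hydroxy-N-methoxy-N,4-dimethylcyclohex-3-ene-1-carboxamide | CON(C)C(=O)[C@@H]1CC=C(C)[C@H](O)[C@@H]1O[Si](C)(C)C(C)(C)C | intermediate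
21 | (1R,5S,6R)-6-(tert-butyldimethylsilyloxy)-N-methoxy-N,4-dimethyl-5-(triethylsilyloxy)cyclohex-3-ene-1-carboxamide | CON(C)C(=O)[C@@H]1CC=C(C)[C@H](O[Si](CC)(CC)CC)[C@@H]1O[Si](C)(C)C(C)(C)C | intermediate
22 | 1-[(1R,5S,6R)-6-(tert-butyldimethylsilyloxy)-4-methyl-5-(triethylsilyloxy)cyclohex-3-en-1-yl]ethan-1-one | CC(=O)[C@@H]1CC=C(C)[C@H](O[Si](CC)(CC)CC)[C@@H]1O[Si](C)(C)C(C)(C)C | intermediate
23 | potassium enolate of 22 (terminal) | C=C(O[K])[C@@H]1CC=C(C)[C@H](O[Si](CC)(CC)CC)[C@@H]1O[Si](C)(C)C(C)(C)C | intermediate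
24 | 1-[(1R,5S,6R)-6-(tert-butyldimethylsilyloxy)-4-methyl-5-(triethylsilyloxy)cyclohex-3-en-1-yl]ethenyl trifluoromethanesulfonate | C=C(OS(=O)(=O)C(F)(F)F)[C@@H]1CC=C(C)[C@H](O[Si](CC)(CC)CC)[C@@H]1O[Si](C)(C)C(C)(C)C | intermediate
25 | 4-methylpent-3-en-1-ol | CC(C)=CCCO | starting material
26 | 4-methylpent-3-enal | CC(C)=CCC=O | intermediate
27 | alkenylchromium dichloride derived from 24 | C=C([Cr](Cl)Cl)[C@@H]1CC=C(C)[C@H](O[Si](CC)(CC)CC)[C@@H]1O[Si](C)(C)C(C)(C)C | intermediate
28 | (4S,5R,6S)-5-(tert-butyldimethylsilyloxy)-4-(triethylsilyloxy)bisabola-2,7(14),10-trien-8-ol, C8 epimers | C=C(C(O)CC=C(C)C)[C@@H]1CC=C(C)[C@H](O[Si](CC)(CC)CC)[C@@H]1O[Si](C)(C)C(C)(C)C | intermediate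
29 | (4S,5R,6S)-5-(tert-butyldimethylsilyloxy)-4-(triethylsilyloxy)bisabola-2,7(14),10-trien-8-one | C=C(C(=O)CC=C(C)C)[C@@H]1CC=C(C)[C@H](O[Si](CC)(CC)CC)[C@@H]1O[Si](C)(C)C(C)(C)C | intermediate
30 | (4S,5R,6S,8S)-5-(tert-butyldimethylsilyloxy)-4-(triethylsilyloxy)bisabola-2,7(14),10-trien-8-ol | C=C([C@H](CC=C(C)C)O)[C@@H]1CC=C(C)[C@H](O[Si](CC)(CC)CC)[C@@H]1O[Si](C)(C)C(C)(C)C | intermediate
31 | angelic acid, (Z)-2-methylbut-2-enoic acid | C/C=C(/C)C(=O)O | starting material
32 | angelic 2,4,6-trichlorobenzoic anhydride | C/C=C(/C)C(=O)OC(=O)c1c(Cl)cc(Cl)cc1Cl | intermediate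
33 | (4S,5R,6S,8S)-5-(tert-butyldimethylsilyloxy)-4-(triethylsilyloxy)bisabola-2,7(14),10-trien-8-yl angelate | C=C([C@H](CC=C(C)C)OC(=O)/C(C)=C\C)[C@@H]1CC=C(C)[C@H](O[Si](CC)(CC)CC)[C@@H]1O[Si](C)(C)C(C)(C)C | intermediate
34 | (4S,5R,6S,8S)-4,5-dihydroxybisabola-2,7(14),10-trien-8-yl angelate | C=C([C@H](CC=C(C)C)OC(=O)/C(C)=C\C)[C@@H]1CC=C(C)[C@H](O)[C@@H]1O | intermediate
35 | (5R,6S,8S)-5-hydroxy-4-oxobisabola-2,7(14),10-trien-8-yl angelate | C=C([C@H](CC=C(C)C)OC(=O)/C(C)=C\C)[C@@H]1CC=C(C)C(=O)[C@@H]1O | intermediate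
36 | (5R,6S,8S)-4-oxobisabola-2,7(14),10-triene-5,8-diyl diangelate | C=C([C@H](CC=C(C)C)OC(=O)/C(C)=C\C)[C@@H]1CC=C(C)C(=O)[C@@H]1OC(=O)/C(C)=C\C | intermediate
37 | (4S,5R,6S,8S)-4-hydroxybisabola-2,7(14),10-triene-5,8-diyl diangelate | C=C([C@H](CC=C(C)C)OC(=O)/C(C)=C\C)[C@@H]1CC=C(C)[C@H](O)[C@@H]1OC(=O)/C(C)=C\C | intermediate
38 | (2S,3R,4R,5R,6S,8S)-2,3-epoxy-4-hydroxybisabola-7(14),10-diene-5,8-diyl diangelate | C=C([C@H](CC=C(C)C)OC(=O)/C(C)=C\C)[C@@H]1C[C@@H]2O[C@]2(C)[C@H](O)[C@@H]1OC(=O)/C(C)=C\C | intermediate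
39 | CNP0235377.1, (2S,3R,4R,5R,6S,8S,10R)-2,3:10,11-diepoxy-4-hydroxybisabol-7(14)-ene-5,8-diyl diangelate | C=C([C@H](C[C@H]1OC1(C)C)OC(=O)/C(C)=C\C)[C@@H]1C[C@@H]2O[C@]2(C)[C@H](O)[C@@H]1OC(=O)/C(C)=C\C | target

**Step count**

Total step count: 26. Longest linear sequence: 24 steps (steps 1 to 14, 16 to 18 and 20 to 26, from 1 to 39); steps 15 and 19 are one-step branches.

**Steps most likely to fail**

Step 11 (ring closure). The alkenylchromium may be protonated, or the C–I bond reduced, faster than the hindered α-silyloxy aldehyde is attacked, and intermolecular addition may compete with closure. The fallback closes ring A at C2=C3 by ring-closing metathesis instead of at C3–C4. It sets out from 9, which is acylated with pent-4-enoyl chloride (n-BuLi, THF, –78 °C) to (R)-4-benzyl-3-(pent-4-enoyl)-1,3-oxazolidin-2-one F1. The boron aldol of step 6 with 12 gives the syn adduct F2. Transamidation, silylation, primary desilylation and Dess–Martin oxidation as in steps 7 to 10 give the Weinreb amide F3, the bis-silyl ether F4, the primary alcohol F5 and the aldehyde F6. Isopropenylmagnesium bromide (THF, –78 °C) adds to the aldehyde in preference to the Weinreb amide and gives the diene carbinol F7. RuCl2(=CHPh)(H2IMes)(PCy3), the second-generation Grubbs catalyst, in CH2Cl2 at 40 °C then closes the ring with loss of ethene, and the fallback comes back to the route at 20.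

Step 9 (with step 10). The freed C4 hydroxyl may attack the C7 amide and form a five-membered lactone with loss of N,O-dimethylhydroxylamine, and the two silyl ethers may be discriminated incompletely. The fallback carries C4 as a vinyl carbon, so that no free C4 hydroxyl ever exists. It sets out from 11, whose boron aldol with acrolein under the conditions of step 6 gives the allylic alcohol F8. Transamidation as in step 7 gives the Weinreb amide F9 and silylation as in step 8 gives the silyl ether F10. Lemieux–Johnson cleavage (OsO4 cat., NaIO4, 2,6-lutidine, dioxane/water) then cuts the monosubstituted alkene with loss of formaldehyde; the iodine-bearing trisubstituted alkene is deactivated towards OsO4. The fallback comes back to the route at 18.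

Step 16 (side-chain coupling). The β,γ double bond of 26 may migrate into conjugation, or 26 may self-condense under the Lewis acidic chromium salts, and the hindered triflate may be activated too slowly. The fallback brings in C8 as a configurationally defined α-oxygenated organolithium and forms C7=C14 by carbonyl methylenation. It sets out from 25 and 21. Alcohol 25 is converted with iPr2NCOCl (NaH, THF) into 4-methylpent-3-enyl N,N-diisopropylcarbamate F11. s-BuLi with (+)-sparteine (Et2O, –78 °C) removes one enantiotopic C8 proton and gives the (R)-configured lithiated carbamate F12. F12 acylates Weinreb amide 21 with retention to the α-carbamoyloxy ketone F13. Cp2TiMe2 (toluene, 70 °C, Petasis methylenation) converts the C7 ketone into the 1,1-disubstituted alkene F14, and LiAlH4 (THF, 0 °C to rt) removes the carbamoyl group. The fallback comes back to the route at 30 and replaces steps 13 to 18.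

**Further compounds**

F1 | step 11 | (R)-4-benzyl-3-(pent-4-enoyl)-1,3-oxazolidin-2-one | C=CCCC(=O)N1C(=O)OC[C@H]1Cc1ccccc1
F2 | step 11 | (R)-4-benzyl-3-[(2R,3R)-2-allyl-4-(tert-butyldimethylsilyloxy)-3-hydroxybutanoyl]-1,3-oxazolidin-2-one | O=C([C@H](CC=C)[C@@H](O)CO[Si](C)(C)C(C)(C)C)N1C(=O)OC[C@H]1Cc1ccccc1
F3 | step 11 | (2R,3R)-2-allyl-4-(tert-butyldimethylsilyloxy)-3-hydroxy-N-methoxy-N-methylbutanamide | CON(C)C(=O)[C@H](CC=C)[C@@H](O)CO[Si](C)(C)C(C)(C)C
F4 | step 11 | (2R,3R)-2-allyl-3,4-bis(tert-butyldimethylsilyloxy)-N-methoxy-N-methylbutanamide | CON(C)C(=O)[C@H](CC=C)[C@@H](O[Si](C)(C)C(C)(C)C)CO[Si](C)(C)C(C)(C)C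
F5 | step 11 | (2R,3R)-2-allyl-3-(tert-butyldimethylsilyloxy)-4-hydroxy-N-methoxy-N-methylbutanamide | CON(C)C(=O)[C@H](CC=C)[C@@H](O[Si](C)(C)C(C)(C)C)CO
F6 | step 11 | (2R,3R)-2-allyl-3-(tert-butyldimethylsilyloxy)-N-methoxy-N-methyl-4-oxobutanamide | CON(C)C(=O)[C@H](CC=C)[C@@H](O[Si](C)(C)C(C)(C)C)C=O
F7 | step 11 | (2R,3R)-2-allyl-3-(tert-butyldimethylsilyloxy)-4-hydroxy-N-methoxy-N,5-dimethylhex-5-enamide, C4 epimers | CON(C)C(=O)[C@H](CC=C)[C@@H](O[Si](C)(C)C(C)(C)C)C(O)C(C)=C
F8 | step 9 | (R)-4-benzyl-3-[(2R,3S)-3-hydroxy-2-[(Z)-3-iodobut-2-enyl]pent-4-enoyl]-1,3-oxazolidin-2-one | O=C([C@H](C/C=C(/C)I)[C@@H](O)C=C)N1C(=O)OC[C@H]1Cc1ccccc1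
F9 | step 9 | (2R,3S)-3-hydroxy-2-[(Z)-3-iodobut-2-enyl]-N-methoxy-N-methylpent-4-enamide | CON(C)C(=O)[C@H](C/C=C(/C)I)[C@@H](O)C=C
F10 | step 9 | (2R,3S)-3-(tert-butyldimethylsilyloxy)-2-[(Z)-3-iodobut-2-enyl]-N-methoxy-N-methylpent-4-enamide | CON(C)C(=O)[C@H](C/C=C(/C)I)[C@@H](O[Si](C)(C)C(C)(C)C)C=C
F11 | step 16 | 4-methylpent-3-enyl N,N-diisopropylcarbamate | CC(C)=CCCOC(=O)N(C(C)C)C(C)C
F12 | step 16 | (R)-1-lithio-4-methylpent-3-enyl N,N-diisopropylcarbamate (sparteine complex) | [Li][C@H](CC=C(C)C)OC(=O)N(C(C)C)C(C)C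
F13 | step 16 | (4S,5R,6R,8S)-5-(tert-butyldimethylsilyloxy)-7-oxo-4-(triethylsilyloxy)-14-norbisabola-2,10-dien-8-yl N,N-diisopropylcarbamate | O=C([C@H](CC=C(C)C)OC(=O)N(C(C)C)C(C)C)[C@@H]1CC=C(C)[C@H](O[Si](CC)(CC)CC)[C@@H]1O[Si](C)(C)C(C)(C)C
F14 | step 16 | (4S,5R,6S,8S)-5-(tert-butyldimethylsilyloxy)-4-(triethylsilyloxy)bisabola-2,7(14),10-trien-8-yl N,N-diisopropylcarbamate | C=C([C@H](CC=C(C)C)OC(=O)N(C(C)C)C(C)C)[C@@H]1CC=C(C)[C@H](O[Si](CC)(CC)CC)[C@@H]1O[Si](C)(C)C(C)(C)C
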